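**Plan**
- Retrosynthesis: each C≡C is taken back to an aryl ketone (ring–CH2–CO–Ar), the two CO–C5(bithiophene) bonds are cut, and the two CH2CO2H arms are rejoined as the CH=CH of a cyclohexene.
- The cyclobutane is then cut at C1–C4 and C2–C3. Its adjacent CH2 carbons (C3, C4) become a two-carbon ketene unit; the cis CH pair (C1, C2) with the first two carbons of each arm becomes cyclohexa-1,4-diene.
- Enabling feature: a four-membered ring with two neighbouring unsubstituted CH2 carbons and two cis CH carbons whose arms are each two carbons long, so a Z-alkene held in a six-membered ring can carry both masked arms as a tether.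
- Forward: the four-membered ring is closed first, chlorine and the carbonyl are excised, the six-membered ring is opened to the diacid, one molecule of 2,2'-bithiophene is attached to each arm by acylation, and the alkynes are made last.
- Stereochemistry: the cis pair comes from suprafacial ketene addition to the ring (Z) alkene and is locked by the cis ring fusion until the carbonyl is gone. The target is meso, so no absolute control is needed.

Key step: step 1

Remark: the target SMILES describes the cis-1,2-disubstituted (1R,2S, meso) cyclobutane. Intermediates 4–6 are chiral only through the placement of C=O against CCl2/CH2 and are carried as racemates.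

**Step 1**
Reactants: 1 cyclohexa-1,4-diene; 2 trichloroacetyl chloride
Product: 4 cis-8,8-dichlorobicyclo[4.2.0]oct-3-en-7-one (racemic), via dichloroketene 3 (not isolated)
Conditions: Zn(Cu) couple, 1 (3 equiv), Et2O, DME (1 equiv), 2 added slowly, 35 °C
Reagents that add atoms: none
Why: Zinc strips two chlorines from 2 to give dichloroketene 3, which adds to one ring alkene of 1 in a concerted, asynchronous [π2s+π2a] ketene–alkene cycloaddition; the closest known reaction is dichloroketene addition to unactivated cis-cycloalkenes such as cyclopentene and cyclohexene. The carbonyl carbon bonds to one alkene carbon and the CCl2 carbon to the other, so the cyclobutanone closes by intermolecular [2+2] cycloaddition as a ring fused to the six-membered ring. Both new CH stereocentres arise from suprafacial delivery to an alkene that is Z because it lies in a six-membered ring, so the fusion must be cis. The two alkene carbons are equivalent, so no regiochemistry is at stake; the selectivity needed is mono-addition, secured by a threefold excess of the inexpensive diene and slow addition of 2. DME ties up ZnCl2 so the ketene does not polymerise, and the hydrocarbon substrate carries nothing that ZnCl2 or the electrophilic ketene could attack besides the alkene.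

**Step 2**
Reactants: 4 cis-8,8-dichlorobicyclo[4.2.0]oct-3-en-7-one
Product: 5 cis-bicyclo[4.2.0]oct-3-en-7-one (racemic)
Conditions: Zn dust, AcOH, rt to 60 °C
Reagents that add atoms: none
Why: Zinc-mediated reductive dehalogenation of an α,α-dichloro ketone through zinc enolates that AcOH protonates at C8; the ring-fusion carbons are not involved, and the one α to the carbonyl could in any case only return the far more stable cis fusion.

**Step 3**
Reactants: 5 cis-bicyclo[4.2.0]oct-3-en-7-one
Product: 7 cis-bicyclo[4.2.0]oct-3-ene, via ketone hydrazone 6 (not isolated)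
Conditions: N2H4·H2O, diethylene glycol, 120 °C; then KOH, 200 °C under N2, product distilled out and taken into pentane
Reagents that add atoms: none
Why: Wolff–Kishner reduction (Huang-Minlon procedure): hydrazone 6 tautomerises under KOH, loses N2 and the carbanion is protonated; the isolated alkene is inert under air-free conditions, and the ring fusion cannot epimerise because a trans-fused bicyclo[4.2.0]octene is prohibitively strained.

**Step 4**
Reactants: 7 cis-bicyclo[4.2.0]oct-3-ene
Product: 8 2,2'-(cis-cyclobutane-1,2-diyl)diacetic acid
Conditions: RuCl3·xH2O (2 mol %), NaIO4 (4.2 equiv), EtOAc/MeCN/H2O, rt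
Reagents that add atoms: sodium periodate, [Na+].[O-]I(=O)(=O)=O; water, O
Why: RuO4 generated catalytically from RuCl3 and NaIO4 cleaves the 1,2-disubstituted alkene oxidatively to two carboxylic acids, opening the six-membered tether into the two CH2CO2H arms; the ring CH stereocentres are β to the new carbonyls and cannot epimerise.

**Step 5**
Reactants: 8 2,2'-(cis-cyclobutane-1,2-diyl)diacetic acid; 9 2,2'-bithiophene (one molecule for each arm, two in all)
Product: 11 2,2'-(cis-cyclobutane-1,2-diyl)bis{1-[5-(thiophen-2-yl)thiophen-2-yl]ethan-1-one}, via diacyl chloride 10 (not isolated)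
Conditions: (COCl)2, cat. DMF, CH2Cl2, 0 °C to rt, evaporate; then AlCl3 (2.4 equiv), CH2Cl2, 0 °C, 9 (2.5 equiv) added; ice/dilute HCl work-up
Reagents that add atoms: 2,2'-bithiophene (the second molecule of 9), c1csc(-c2cccs2)c1
Why: Acid chloride formation followed by two Friedel–Crafts acylations, each COCl group of 10 reacting with its own molecule of 9 at the free α-position C5, a standard entry to bis(bithienyl) diketones from α,ω-diacyl chlorides; the first acyl group deactivates each bithiophene against a second acylation, and the acylium ions sit one CH2 away from the ring, so neither the cyclobutane nor its stereocentres are affected.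

**Step 6**
Reactants: 11 2,2'-(cis-cyclobutane-1,2-diyl)bis{1-[5-(thiophen-2-yl)thiophen-2-yl]ethan-1-one}
Product: 13 cis-cyclobutane-1,2-diylbis{(1Z)-1-[5-(thiophen-2-yl)thiophen-2-yl]ethene-2,1-diyl} bis(trifluoromethanesulfonate), via dipotassium dienolate 12 (not isolated)
Conditions: KN(SiMe3)2 (2.5 equiv), THF, −78 °C, 11 added dropwise; then PhNTf2 (2.4 equiv), −78 to 0 °C; aq. NH4Cl; filtration through Et3N-deactivated silica
Reagents that add atoms: N-phenylbis(trifluoromethanesulfonimide), O=S(=O)(N(c1ccccc1)S(=O)(=O)C(F)(F)F)C(F)(F)F
Why: Kinetic deprotonation of each aryl ketone at its only α-CH2 should give the Z-enolate (ring substituent anti to the aryl group to avoid allylic strain), which PhNTf2 sulfonylates on oxygen (enol triflate formation); adding 11 to excess base forms the dienolate before a mono-enolate can attack the second ketone, and the ring stereocentres are β to the carbonyls and not acidic.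

**Step 7**
Reactants: 13 bis(enol triflate)
Product: 14 isocardopatine, cis-1,2-bis{[5-(thiophen-2-yl)thiophen-2-yl]ethynyl}cyclobutane (1R,2S, meso)
Conditions: LiN(i-Pr)2 (3 equiv), THF, −78 °C, 30 min; aq. NH4Cl quench at −78 °C; work-up below 30 °C with exclusion of light
Reagents that add atoms: none
Why: Base-induced anti-elimination of triflate from the Z-alkenyl triflates (vinylic H trans to OTf), the standard enol triflate route from ketones to alkynes; at −78 °C the amide base should not metalate the newly propargylic ring C–H, so the cis relationship set in step 1 is retained.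

**Compound list**
1 | cyclohexa-1,4-diene | C1=CCC=CC1 | starting material
2 | trichloroacetyl chloride | O=C(Cl)C(Cl)(Cl)Cl | starting material
3 | dichloroketene (formed in the flask) | O=C=C(Cl)Cl | intermediate
4 | cis-8,8-dichlorobicyclo[4.2.0]oct-3-en-7-one (racemic, one enantiomer drawn) | O=C1[C@H]2CC=CC[C@H]2C1(Cl)Cl | intermediate
5 | cis-bicyclo[4.2.0]oct-3-en-7-one (racemic, one enantiomer drawn) | O=C1[C@H]2CC=CC[C@H]2C1 | intermediate
6 | hydrazone of 5 (formed in the flask, C=N geometry not defined) | NN=C1[C@H]2CC=CC[C@H]2C1 | intermediate
7 | cis-bicyclo[4.2.0]oct-3-ene (meso) | C1=CC[C@H]2CC[C@H]2C1 | intermediate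
8 | 2,2'-(cis-cyclobutane-1,2-diyl)diacetic acid (meso) | OC(=O)C[C@@H]1CC[C@@H]1CC(=O)O | intermediate
9 | 2,2'-bithiophene | c1csc(-c2cccs2)c1 | starting material
10 | 2,2'-(cis-cyclobutane-1,2-diyl)diacetyl dichloride (formed in the flask) | O=C(Cl)C[C@@H]1CC[C@@H]1CC(=O)Cl | intermediate
11 | 2,2'-(cis-cyclobutane-1,2-diyl)bis{1-[5-(thiophen-2-yl)thiophen-2-yl]ethan-1-one} | O=C(C[C@@H]1CC[C@@H]1CC(=O)c1ccc(-c2cccs2)s1)c1ccc(-c2cccs2)s1 | intermediate
12 | dipotassium (Z,Z)-dienolate of 11 (formed in the flask) | [K+].[K+].[O-]/C(=C\[C@@H]1CC[C@@H]1/C=C(\[O-])c1ccc(-c2cccs2)s1)c1ccc(-c2cccs2)s1 | intermediate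
13 | cis-cyclobutane-1,2-diylbis{(1Z)-1-[5-(thiophen-2-yl)thiophen-2-yl]ethene-2,1-diyl} bis(trifluoromethanesulfonate) | O=S(=O)(O/C(=C\[C@@H]1CC[C@@H]1/C=C(\OS(=O)(=O)C(F)(F)F)c1ccc(-c2cccs2)s1)c1ccc(-c2cccs2)s1)C(F)(F)F | intermediate
14 | isocardopatine, cis-1,2-bis{[5-(thiophen-2-yl)thiophen-2-yl]ethynyl}cyclobutane (1R,2S, meso) | C(#C[C@@H]1CC[C@@H]1C#Cc1ccc(-c2cccs2)s1)c1ccc(-c2cccs2)s1 | target

**Step count**
Total steps: 7. Longest linear sequence: 7 steps (from 1 and 2; 9 is a commercial reactant entering in step 5).

**Steps most likely to fail**

Step 6. The mono-enolate may add to the second ketone (intramolecular aldol closing a five-membered ring onto the cyclobutane) faster than it is sulfonylated, or enolisation may stop after one arm. The fallback sets out from 11 and returns at 14 without ever forming an enolate. Condensation of 11 with N2H4·H2O in EtOH should give the bis-hydrazone F1. Oxidation with I2 and 1,1,3,3-tetramethylguanidine in THF (Barton alkenyl iodide synthesis) should give the bis(alkenyl iodide) F2. KOt-Bu in THF at 0 °C then removes HI from both arms to give 14.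

Step 7. The cis configuration may be eroded by propargylic deprotonation and reprotonation once the aryl alkyne has formed, or the amide base may attack sulfur and return the ketone. The fallback sets out from 7 and returns at 14, attaching the bithiophenes only at the end under amine base. Ozonolysis of 7 (O3, CH2Cl2, −78 °C) gives the secondary ozonide F3, which Me2S reduces to 2,2'-(cis-cyclobutane-1,2-diyl)diacetaldehyde F4. Nonafluorobutane-1-sulfonyl fluoride and the phosphazene base P2-Et in DMF convert both CH2CHO groups, through the bis(alkenyl nonaflate) F5, into cis-1,2-diethynylcyclobutane F6. Twofold Sonogashira coupling of F6 with two equivalents of commercial 5-bromo-2,2'-bithiophene (PdCl2(PPh3)2, CuI, i-Pr2NH, THF, 50 °C) gives 14.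

Step 5. The electron-rich bithiophene may oligomerise under the Lewis acid, or one bithiophene may be acylated at both ends and link two diacid units. The fallback sets out from 8 through its diacyl chloride 10 and returns at 11, replacing electrophilic acylation by organolithium addition. Treatment of 10 with MeNHOMe·HCl and pyridine in CH2Cl2 gives the bis(N-methoxy-N-methylamide) F7. 5-Lithio-2,2'-bithiophene F8, made from 9 with n-BuLi in THF at −78 °C, adds once to each Weinreb amide, and aqueous NH4Cl work-up releases 11.

**Further compounds**
F1 | step 6 | bis-hydrazone of 11 (C=N geometry not defined) | NN=C(C[C@@H]1CC[C@@H]1CC(=NN)c1ccc(-c2cccs2)s1)c1ccc(-c2cccs2)s1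
F2 | step 6 | cis-1,2-bis{2-iodo-2-[5-(thiophen-2-yl)thiophen-2-yl]ethenyl}cyclobutane (alkene geometry not defined) | IC(=C[C@@H]1CC[C@@H]1C=C(I)c1ccc(-c2cccs2)s1)c1ccc(-c2cccs2)s1
F3 | step 7 | secondary ozonide of 7, 9,10,11-trioxatricyclo[6.2.1.0(3,6)]undecane with cis cyclobutane fusion (either orientation of the trioxolane) | O1OC2C[C@H]3CC[C@H]3CC1O2
F4 | step 7 | 2,2'-(cis-cyclobutane-1,2-diyl)diacetaldehyde | O=CC[C@@H]1CC[C@@H]1CC=O
F5 | step 7 | cis-cyclobutane-1,2-diylbis(ethene-2,1-diyl) bis(nonafluorobutane-1-sulfonate) (alkene geometry not defined) | FC(F)(F)C(F)(F)C(F)(F)C(F)(F)S(=O)(=O)OC=C[C@@H]1CC[C@@H]1C=COS(=O)(=O)C(F)(F)C(F)(F)C(F)(F)C(F)(F)F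
F6 | step 7 | cis-1,2-diethynylcyclobutane | C#C[C@@H]1CC[C@@H]1C#C
F7 | step 5 | 2,2'-(cis-cyclobutane-1,2-diyl)bis(N-methoxy-N-methylacetamide) | CON(C)C(=O)C[C@@H]1CC[C@@H]1CC(=O)N(C)OC
F8 | step 5 | 5-lithio-2,2'-bithiophene | [Li]c1ccc(-c2cccs2)s1
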